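**Plan** (C1 = ester C=O, then along the chain to C8–C9=C10; ring A = 1,2-dioxane O–O–C3–C4–C5–C6; ring B = trimethylcyclohexene)
1. Cuts, in order: C8–C9 (arm on C6 of ring A / CH terminus of the C9=C10 alkene), giving two electrophiles, primary iodide 15 and (E)-alkenyl iodide 20. Then O–C3 and O–C6 of ring A, then C2–C3.
2. Enabling feature: C8 is a primary carbon gamma to the ring oxygen on quaternary C6 (C8–C7–C6–O). A C8 radical therefore has no beta leaving group and only a slow 4-exo attack on O–O. C9 carries only H, so the E geometry can be fixed in 20 beforehand and carried over with retention.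
3. Forward, half 1: geraniol (supplies C3–C8 and the C6 methyl) → epoxide → 1,3-diol → oxetane C6–C7–C8–O (temporary ring) → aldehyde → crotylation (C1, C2, 2-Me) → mesylate → C6 hydroperoxide → ring A → vinyl to CO2Me → iodide.
4. Forward, half 2: dihydro-β-ionone (ring B) → alkyne → 20. The halves are joined last, so the two electron-rich alkenes never meet O3, H2O2 or chlorite, and ring A never meets base or an organometallic reagent.
5. Stereochemistry: C6 comes from Sharpless epoxidation, then inversion in the oxetane opening. C2 and C3 come from reagent-controlled (Z)-crotylboration, with C3 then inverted in the ring closure. E-C9=C10 comes from syn-carboalumination.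

Key step: step 15

Remark: the SMILES is read as (2S,3S,6S), E at C9=C10, with C2 and C7 cis on ring A.

Step 1
Reactants: 1 geraniol
Product: 2 (2S,3S)-2,3-epoxygeraniol
Conditions: Ti(OiPr)4 (5 mol %), L-(+)-diethyl tartrate (7 mol %), t-BuOOH, 4 Å MS, CH2Cl2, −20 °C
Reagents that add atoms: tert-butyl hydroperoxide, CC(C)(C)OO
Why: Sharpless asymmetric epoxidation touches only the allylic alkene, and the L-(+)-tartrate catalyst delivers oxygen to the face that gives the (2S,3S)-epoxide, which sets the oxygen-bearing quaternary carbon that becomes C6.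

Step 2
Reactants: 2 (2S,3S)-2,3-epoxygeraniol
Product: 3 (3S)-3,7-dimethyloct-6-ene-1,3-diol
Conditions: NaAlH2(OCH2CH2OMe)2, THF, 0 °C → rt; aq. NaOH work-up
Reagents that add atoms: none
Why: In this hydroxyl-directed reductive opening of a 2,3-epoxy alcohol the bound aluminate delivers hydride to the secondary epoxide carbon, so the tertiary C–O bond and its configuration are kept and the 1,3-diol results.

Step 3
Reactants: 3 (3S)-3,7-dimethyloct-6-ene-1,3-diol
Product: 5 (2S)-2-methyl-2-(4-methylpent-3-en-1-yl)oxetane, via primary monotosylate 4 (not isolated)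
Conditions: n-BuLi (1 equiv), THF, 0 °C; TsCl (1 equiv); n-BuLi (1 equiv), 0 → 60 °C
Reagents that add atoms: none
Why: Selective sulfonylation of the primary alkoxide followed by Williamson-type 4-exo-tet closure by the tertiary alkoxide forms the oxetane without touching the C–O bond at the stereocentre, so configuration is retained.

Step 4
Reactants: 5 (2S)-2-methyl-2-(4-methylpent-3-en-1-yl)oxetane
Product: 6 3-[(2S)-2-methyloxetan-2-yl]propanal
Conditions: O3, CH2Cl2–MeOH, −78 °C; Me2S, −78 °C → rt
Reagents that add atoms: ozone, [O-][O+]=O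
Why: Ozonolysis with reductive work-up cleaves the only alkene and unmasks C3 as an aldehyde, while the oxetane is inert to ozone and to the neutral work-up.

Step 5
Reactants: 6 3-[(2S)-2-methyloxetan-2-yl]propanal
Product: 8 (3R,4R)-3-methyl-6-[(2S)-2-methyloxetan-2-yl]hex-1-en-4-ol, via diisopinocampheylborinate ester 7 (not isolated)
Conditions: (Z)-2-butene, KOtBu, n-BuLi, THF, −78 → −45 °C; (−)-Ipc2BOMe [from (+)-α-pinene], −78 °C; BF3·OEt2 (matched to the borate, none left free); 6, −78 °C; NaOH, H2O2, 0 °C → rt
Reagents that add atoms: (Z)-2-butene, C/C=C\C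
Why: Brown asymmetric crotylboration runs through a closed Zimmerman–Traxler chair, so the Z-crotyl geometry gives the syn methyl/hydroxyl pair and the (+)-α-pinene-derived ligands choose the aldehyde face that gives the (3R,4R)-alcohol, independently of the remote oxetane centre.

Step 6
Reactants: 8 (3R,4R)-3-methyl-6-[(2S)-2-methyloxetan-2-yl]hex-1-en-4-ol
Product: 9 (3R,4R)-3-methyl-6-[(2S)-2-methyloxetan-2-yl]hex-1-en-4-yl methanesulfonate
Conditions: MsCl, Et3N, CH2Cl2, 0 °C
Reagents that add atoms: methanesulfonyl chloride, CS(=O)(=O)Cl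
Why: Sulfonate ester formation at oxygen leaves the carbinol carbon (C3) untouched, makes it the electrophile for ring closure and removes the hydroxyl that could otherwise open the acid-labile oxetane.

Step 7
Reactants: 9 (3R,4R)-3-methyl-6-[(2S)-2-methyloxetan-2-yl]hex-1-en-4-yl methanesulfonate
Product: 10 (3R,4R,7R)-7-hydroperoxy-9-hydroxy-3,7-dimethylnon-1-en-4-yl methanesulfonate
Conditions: anhydrous H2O2 in Et2O (excess), TMSOTf (0.2 equiv), Et2O, −78 → −20 °C
Reagents that add atoms: hydrogen peroxide, OO
Why: In this Lewis-acid-promoted perhydrolysis of a 2,2-disubstituted oxetane the silylated ring is opened at its tertiary carbon C6 by H2O2 from the rear in a borderline SN2 process, so C6 should be inverted to the configuration of the target, the ring oxygen is released as the C8 hydroxyl, and mesylate and vinyl group stay inert.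

Step 8
Reactants: 10 (3R,4R,7R)-7-hydroperoxy-9-hydroxy-3,7-dimethylnon-1-en-4-yl methanesulfonate
Product: 11 2-{(3R,6S)-6-[(2R)-but-3-en-2-yl]-3-methyl-1,2-dioxan-3-yl}ethan-1-ol
Conditions: KOtBu (1.0 equiv), 18-crown-6, THF, 0 °C
Reagents that add atoms: none
Why: In this intramolecular alkylation of a hydroperoxide (6-exo-tet SN2) only the more acidic OOH is deprotonated, and the peroxy anion displaces the C3 mesylate with inversion, which closes ring A with C2 and C7 cis.

Step 9
Reactants: 11 2-{(3R,6S)-6-[(2R)-but-3-en-2-yl]-3-methyl-1,2-dioxan-3-yl}ethan-1-ol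
Product: 12 (2S)-2-[(3S,6R)-6-(2-hydroxyethyl)-6-methyl-1,2-dioxan-3-yl]propanal
Conditions: O3, CH2Cl2–MeOH, −78 °C; Me2S, −78 °C → rt; used crude
Reagents that add atoms: ozone, [O-][O+]=O
Why: Ozonolysis with dimethyl sulfide work-up turns the vinyl group into the C1 aldehyde under neutral conditions that neither reduce the dialkyl peroxide nor epimerise C2.

Step 10
Reactants: 12 (2S)-2-[(3S,6R)-6-(2-hydroxyethyl)-6-methyl-1,2-dioxan-3-yl]propanal
Product: 13 (2S)-2-[(3S,6R)-6-(2-hydroxyethyl)-6-methyl-1,2-dioxan-3-yl]propanoic acid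
Conditions: NaClO2, NaH2PO4, 2-methyl-2-butene, t-BuOH/H2O, 0 °C → rt
Reagents that add atoms: sodium chlorite, [Na+].[O-]Cl=O
Why: Pinnick oxidation at buffered, weakly acidic pH oxidises only the aldehyde, so the primary alcohol, the peroxide and the C2 stereocentre are kept.

Step 11
Reactants: 13 (2S)-2-[(3S,6R)-6-(2-hydroxyethyl)-6-methyl-1,2-dioxan-3-yl]propanoic acid
Product: 14 methyl (2S)-2-[(3S,6R)-6-(2-hydroxyethyl)-6-methyl-1,2-dioxan-3-yl]propanoate
Conditions: TMSCHN2, toluene/MeOH, 0 °C
Reagents that add atoms: (trimethylsilyl)diazomethane, C[Si](C)(C)C=[N+]=[N-]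
Why: Diazoalkane esterification methylates only the carboxylic acid without base, so retro-oxa-Michael opening of the beta-peroxy ester and epimerisation at C2 are avoided.

Step 12
Reactants: 14 methyl (2S)-2-[(3S,6R)-6-(2-hydroxyethyl)-6-methyl-1,2-dioxan-3-yl]propanoate
Product: 15 methyl (2S)-2-[(3S,6R)-6-(2-iodoethyl)-6-methyl-1,2-dioxan-3-yl]propanoate
Conditions: I2, PPh3, imidazole (premixed, I2 in slight excess over PPh3), CH2Cl2, 0 °C
Reagents that add atoms: iodine, II
Why: In this Appel-type iodination the preformed iodophosphonium salt activates the primary C8 hydroxyl for SN2 attack by iodide, and because no free phosphine is left the O–O bond should not be deoxygenated.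

Step 13
Reactants: 16 dihydro-β-ionone
Product: 18 2-(but-3-yn-1-yl)-1,3,3-trimethylcyclohex-1-ene, via enol diethyl phosphate 17 (not isolated)
Conditions: LiN(iPr)2 (1.05 equiv), THF, −78 °C; ClP(O)(OEt)2, −78 °C → rt; LiN(iPr)2 (2.3 equiv), −78 °C → rt; H2O
Reagents that add atoms: none
Why: Kinetic deprotonation at the methyl group, O-phosphorylation and base-induced beta-elimination make up the established conversion of a methyl ketone into a terminal alkyne through its enol phosphate.

Step 14
Reactants: 18 2-(but-3-yn-1-yl)-1,3,3-trimethylcyclohex-1-ene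
Product: 20 2-[(3E)-4-iodo-3-methylbut-3-en-1-yl]-1,3,3-trimethylcyclohex-1-ene, via (E)-alkenyldimethylalane 19 (not isolated)
Conditions: Me3Al (2 equiv), Cp2ZrCl2 (0.25 equiv), CH2Cl2, 0 °C → rt; I2, THF, −30 → 0 °C
Reagents that add atoms: trimethylaluminium, C[Al](C)C; iodine, II
Why: Negishi zirconium-catalysed carboalumination adds methyl and aluminium syn across the terminal alkyne with aluminium at the terminus, iodinolysis proceeds with retention to the E-iodide, and the hindered tetrasubstituted alkene of ring B is not carbometalated.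

Step 15
Reactants: 15 methyl (2S)-2-[(3S,6R)-6-(2-iodoethyl)-6-methyl-1,2-dioxan-3-yl]propanoate; 20 2-[(3E)-4-iodo-3-methylbut-3-en-1-yl]-1,3,3-trimethylcyclohex-1-ene (1.5 equiv)
Product: 21 methyl (2S)-2-{(3S,6S)-6-methyl-6-[(3E)-4-methyl-6-(2,6,6-trimethylcyclohex-1-en-1-yl)hex-3-en-1-yl]-1,2-dioxan-3-yl}propanoate (target)
Conditions: NiBr2(MeOCH2CH2OMe) (10 mol %), 4,4'-di-tert-butyl-2,2'-bipyridine (12 mol %), (Me2N)2C=C(NMe2)2 (TDAE, 1.5 equiv), N,N-dimethylacetamide, rt, Ar, dark
Reagents that add atoms: none
Why: Zerovalent nickel–bipyridine inserts into the C9–I bond of 20 with retention to give an alkenyl complex of divalent nickel, a monovalent nickel species abstracts iodine from 15 to give the primary C8 radical, capture of this radical gives a trivalent alkyl(alkenyl)nickel that forms C8–C9 by reductive elimination, and TDAE returns nickel to its low-valent states. The closest known reaction type is the nickel-catalysed reductive cross-electrophile coupling of alkenyl halides with unactivated primary alkyl halides, which has also been run with TDAE as a homogeneous reductant. No ring is closed and no stereocentre is created: the E geometry at C9=C10 is that of 20, because insertion and reductive elimination at an alkenyl carbon keep configuration, and C2, C3 and C6 are spectators. Cross-selectivity over dimerisation rests on the different activation modes of the two iodides (two-electron insertion at the sp2 carbon, halogen abstraction at the sp3 carbon) and is helped by the excess of the cheap partner 20. Selectivity for C–I over O–O is needed and should be secured because TDAE is far too weak for outer-sphere reduction of a dialkyl peroxide, the O–O bond of ring A is shielded by quaternary C6 and the branched substituent on C3, and the C8 radical sits gamma to the ring oxygen, where no beta-scission and only a slow 4-exo displacement at oxygen is open to it. The medium holds no base, no organometallic reagent and no phosphine, which spares C2–H (epimerisation, retro-oxa-Michael opening), C3–H (Kornblum–DeLaMare fragmentation) and the methyl ester.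

**Compound list**
1 | geraniol, (2E)-3,7-dimethylocta-2,6-dien-1-ol | CC(C)=CCC/C(C)=C/CO | starting material
2 | (2S,3S)-2,3-epoxygeraniol | CC(C)=CCC[C@]1(C)O[C@H]1CO | intermediate
3 | (3S)-3,7-dimethyloct-6-ene-1,3-diol | CC(C)=CCC[C@@](O)(C)CCO | intermediate
4 | (3S)-3-hydroxy-3,7-dimethyloct-6-en-1-yl 4-methylbenzenesulfonate (not isolated) | CC(C)=CCC[C@@](O)(C)CCOS(=O)(=O)c1ccc(C)cc1 | intermediate
5 | (2S)-2-methyl-2-(4-methylpent-3-en-1-yl)oxetane | CC(C)=CCC[C@@]1(C)CCO1 | intermediate
6 | 3-[(2S)-2-methyloxetan-2-yl]propanal | O=CCC[C@@]1(C)CCO1 | intermediate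
7 | diisopinocampheylborinate ester of 8 (not isolated) | C=C[C@@H](C)[C@H](OB([C@@H]1C[C@@H]2C[C@H]([C@H]1C)C2(C)C)[C@@H]1C[C@@H]2C[C@H]([C@H]1C)C2(C)C)CC[C@@]1(C)CCO1 | intermediate
8 | (3R,4R)-3-methyl-6-[(2S)-2-methyloxetan-2-yl]hex-1-en-4-ol | C=C[C@@H](C)[C@H](O)CC[C@@]1(C)CCO1 | intermediate
9 | (3R,4R)-3-methyl-6-[(2S)-2-methyloxetan-2-yl]hex-1-en-4-yl methanesulfonate | C=C[C@@H](C)[C@H](OS(C)(=O)=O)CC[C@@]1(C)CCO1 | intermediate
10 | (3R,4R,7R)-7-hydroperoxy-9-hydroxy-3,7-dimethylnon-1-en-4-yl methanesulfonate | C=C[C@@H](C)[C@H](OS(C)(=O)=O)CC[C@](C)(CCO)OO | intermediate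
11 | 2-{(3R,6S)-6-[(2R)-but-3-en-2-yl]-3-methyl-1,2-dioxan-3-yl}ethan-1-ol | C=C[C@@H](C)[C@@H]1CC[C@](C)(CCO)OO1 | intermediate
12 | (2S)-2-[(3S,6R)-6-(2-hydroxyethyl)-6-methyl-1,2-dioxan-3-yl]propanal | O=C[C@@H](C)[C@@H]1CC[C@](C)(CCO)OO1 | intermediate
13 | (2S)-2-[(3S,6R)-6-(2-hydroxyethyl)-6-methyl-1,2-dioxan-3-yl]propanoic acid | OC(=O)[C@@H](C)[C@@H]1CC[C@](C)(CCO)OO1 | intermediate
14 | methyl (2S)-2-[(3S,6R)-6-(2-hydroxyethyl)-6-methyl-1,2-dioxan-3-yl]propanoate | COC(=O)[C@@H](C)[C@@H]1CC[C@](C)(CCO)OO1 | intermediate
15 | methyl (2S)-2-[(3S,6R)-6-(2-iodoethyl)-6-methyl-1,2-dioxan-3-yl]propanoate | COC(=O)[C@@H](C)[C@@H]1CC[C@](C)(CCI)OO1 | intermediate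
16 | dihydro-β-ionone, 4-(2,6,6-trimethylcyclohex-1-en-1-yl)butan-2-one | CC(=O)CCC1=C(C)CCCC1(C)C | starting material
17 | diethyl 4-(2,6,6-trimethylcyclohex-1-en-1-yl)but-1-en-2-yl phosphate (not isolated) | C=C(CCC1=C(C)CCCC1(C)C)OP(=O)(OCC)OCC | intermediate
18 | 2-(but-3-yn-1-yl)-1,3,3-trimethylcyclohex-1-ene | C#CCCC1=C(C)CCCC1(C)C | intermediate
19 | dimethyl[(1E)-2-methyl-4-(2,6,6-trimethylcyclohex-1-en-1-yl)but-1-en-1-yl]alane (not isolated) | C[Al](C)/C=C(\C)CCC1=C(C)CCCC1(C)C | intermediate
20 | 2-[(3E)-4-iodo-3-methylbut-3-en-1-yl]-1,3,3-trimethylcyclohex-1-ene | I/C=C(\C)CCC1=C(C)CCCC1(C)C | intermediate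
21 | methyl (2S)-2-{(3S,6S)-6-methyl-6-[(3E)-4-methyl-6-(2,6,6-trimethylcyclohex-1-en-1-yl)hex-3-en-1-yl]-1,2-dioxan-3-yl}propanoate | COC(=O)[C@@H](C)[C@@H]1CC[C@](C)(CC/C=C(\C)CCC2=C(C)CCCC2(C)C)OO1 | target

Total steps: 15. Longest linear sequence: 13 (steps 1–12, then 15).

**Steps most likely to fail**

1. **Step 15.**
   - What may go wrong: low-valent nickel may reduce or insert into the O–O bond of ring A. The two iodides may dimerise or be hydrodehalogenated. The alkene geometry may erode through isomerisation of the alkenylnickel species.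
   - Fallback: leave the reductive radical manifold for a polar, redox-neutral Negishi coupling with a preformed nucleophile. It sets out from 20. Iodine–lithium exchange (t-BuLi, Et2O, −78 °C) and transmetalation with ZnBr2 give (E)-alkenylzinc bromide F1. F1 is coupled with 15 under PdCl2(IPr)(3-chloropyridine) (IPr = 1,3-bis(2,6-diisopropylphenyl)imidazol-2-ylidene) and LiBr in THF/N-methylpyrrolidone at rt. No reducing agent and no phosphine are present, and the organozinc is too mild for the ester and the peroxide. The fallback comes back to the route at 21.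

2. **Step 7.**
   - What may go wrong: ionisation to a free tertiary cation may outrun rear-side attack, with loss of configurational purity at C6 and elimination to alkenes. The new hydroperoxide may also rearrange under acid.
   - Fallback: replace the ionic opening by a radical peroxidation and give up control at C6. It sets out from 9. Al(C6F5)3-catalysed isomerisation of the oxetane gives homoallylic alcohol F2. Mukaiyama–Isayama hydroperoxysilylation (Co(thd)2, O2, Et3SiH, 1,2-dichloroethane, rt) should act faster on the 1,1-disubstituted alkene than on the vinyl group and gives triethylsilyl peroxide F3 as both C6 epimers. n-Bu4NF in THF frees the peroxy anion, which closes ring A in the same flask. The cis and trans dioxanes are separated by chromatography, and the fallback comes back to the route at 11.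

3. **Step 8.**
   - What may go wrong: displacement at the beta-branched secondary carbon may be slow. E2 loss of the mesylate toward the conjugated diene may then compete, as may base-induced fragmentation of the product at C3–H.
   - Fallback: form the O–C3 bond by conjugate addition instead of substitution, trading stereocontrol at C2 and C3 for brevity. It sets out from 6. Wittig olefination with Ph3P=C(CH3)CO2Me (CH2Cl2, rt) gives (E)-enoate F4. Perhydrolysis as in step 7 gives hydroperoxy enoate F5. Et2NH in CF3CH2OH triggers the 6-exo-trig intramolecular oxa-Michael addition. The C2/C3 diastereomers are separated by chromatography, and the fallback comes back to the route at 14.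

**Further compounds**
F1 | step 15 | bromo[(1E)-2-methyl-4-(2,6,6-trimethylcyclohex-1-en-1-yl)but-1-en-1-yl]zinc | Br[Zn]/C=C(\C)CCC1=C(C)CCCC1(C)C
F2 | step 7 | (3R,4R)-9-hydroxy-3-methyl-7-methylidenenon-1-en-4-yl methanesulfonate | C=C[C@@H](C)[C@H](OS(C)(=O)=O)CCC(=C)CCO
F3 | step 7 | (3R,4R)-9-hydroxy-3,7-dimethyl-7-(triethylsilylperoxy)non-1-en-4-yl methanesulfonate, both C7 epimers | C=C[C@@H](C)[C@H](OS(C)(=O)=O)CCC(C)(CCO)OO[Si](CC)(CC)CC
F4 | step 8 | methyl (2E)-2-methyl-5-[(2S)-2-methyloxetan-2-yl]pent-2-enoate | COC(=O)/C(C)=C/CC[C@@]1(C)CCO1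
F5 | step 8 | methyl (2E,6R)-6-hydroperoxy-8-hydroxy-2,6-dimethyloct-2-enoate | COC(=O)/C(C)=C/CC[C@](C)(CCO)OO
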